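The question before the meeting was when a flask charged with Q holds most J, and how much J that is.

| flask | Q | remark | time |
|---|---|---|---|
| grey | 13 mM | run made earlier |  |
| ochre | 30 mM | run made earlier |  |
| flask | 20 mM |  | 80 min |

| run | time / min | J / % |
|---|---|---|
| grey | 3.00 | 5.7 |
| grey | 6.00 | 16.2 |
| grey | 10.0 | 24.1 |
| grey | 20.0 | 21.3 |
| grey | 30.0 | 11.9 |
| grey | 50.0 | 2.5 |
| grey | 90.0 | 0.5 |
| ochre | 3.00 | 5.6 |
| ochre | 6.00 | 15.4 |
| ochre | 10.0 | 23.8 |
| ochre | 20.0 | 21.5 |
| ochre | 30.0 | 12.2 |
| ochre | 50.0 | 2.9 |
| ochre | 90.0 | 0.2 |

(readings scatter by 0.3 percentage points)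

* time, not beyond 80 min, at which the flask holds most J
* the amount of J, in percent of the Q charged, at that time
* the first time at which J reaches 13 %, in the same percent, in min



The chair noted that the flask's charge lay between those of the grey and ochre runs. She asked whether the charge mattered at all. The analyst proposed one number to answer it. She summed each run's readings over the same times, getting 82.2 % for grey and 81.6 % for ochre. Dividing ochre by grey made time drop out and left 0.993. She then divided ln of that ratio by ln of the charge ratio, which gave s = −0.00876. She called s the charge exponent: the slope of ln(summed percent J) against ln(charge).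

The sums differ by 0.6 percentage points, she said, and the scatter of such a difference is 1.1 points. So s, as read, cannot be told from zero. Her reckoning was that each flask reading equals the grey reading times (flask charge / grey charge)^s, a factor of 0.996. It gave no peak time of its own.

The forecaster then gave his numbers. He put the peak at 13 min (11 min to 15 min), holding 25 % (24.2 % to 26.5 %), and J reaching the level at 5.1 min (4.8 min to 5.4 min). His ground was that the runs “agree within scatter, so the kinetics look first-order overall”.

The flask peaks at 13.1 min with 25.4 % and first reaches the level at 5.14 min, each inside the forecast's range.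

    G → J (k = 0.290 min⁻¹)
    Q → Z (k = 1.50 min⁻¹)
    Z ⇌ G (K = 1.60, k = 0.110 min⁻¹)
    J → L (k = 0.140 min⁻¹)
    Q → X (k = 0.0510 min⁻¹)

The grey run's highest value without the scatter, 25.4 %, times the factor gives 25.3 % for this flask, which holds 25.4 %. The same reckoning goes to a neighbouring flask, alike but charged with 50 mM of Q. Its factor from this flask is 0.992, so its peak is reckoned at 25.2 %. That neighbour's peak is 25.4 %. At 80.0 min it holds 96.3 % of L.

The runs are simulated on assumed constants; the scatter is artificial.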